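## Structural features

The target is a labdane-type trans-decalin (rings A and B) whose C9 carries a two-carbon tether (C11, C12) to a 1,1-disubstituted alkene at C13. C13 in turn bears a 1,2-dioxane (C14, C15, C16, C17 and two oxygens) that is trans-fused along C16–C17 to a γ-lactone (oxygen on C16, C18, carbonyl C19). The decalin holds six stereocentres in one unbroken run: C4 (axial β-methyl, equatorial α-CO2Me), C5, C10, C9, C8 (equatorial α-hydroxyl under an axial β-methyl) and C6 (equatorial α-hydroxyl). The bicyclic peroxide holds three more, C14 (R), C16 (S) and C17 (R), with C16 and C17 adjacent and C14 one methylene away. The two stereochemical domains are insulated by C11–C13, so the peroxide centres must be set by reagents and not by the decalin. Fragile groups are the O–O bond (phosphines, low-valent metals, hydrides), the allylic peroxy C14–H (base-induced Kornblum–DeLaMare cleavage), the C6 hydroxyl lying peri to the C4 ester (lactonisation), the tertiary C8 hydroxyl (dehydration, ring closure onto any carbonyl at C12 or C13) and the lactone. The real difficulty is the late closure of the dioxane at a secondary allylic carbon that is open to allylic transposition, elimination and ionisation, with the C13 substituent axial on the chair that the trans-fused lactone imposes. The key step exploits the 1,4 relationship between the tertiary peroxy carbon C17 and the secondary allylic C14: a hydroperoxide on C17 and a leaving group on C14 close the six-membered ring by substitution, and since C17–O comes from an epoxide opening and C14–O from a halide displacement, both with inversion, the relative configuration follows from the epoxide and the carbinol.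

## Logic of the disconnections

31 ⇒ 29 (through 30). The acyl bond between C19 and the C16 oxygen is cut and C19 is lowered to the alcohol. A lactone cannot be carried through hydroperoxide chemistry, and if present first it would force the peroxide ring to close onto a rigid trans-fused bicycle. The gain is that the last ring needs no new stereocentre, only an oxidation. The demand is an oxidant that takes a primary alcohol beside an O–O bond and leaves the secondary C6 and tertiary C8 hydroxyls alone.

29 ⇒ 28. The O–Si bonds at C6, C8 and C19 are restored. C6–O must not be free next to the C4 ester while base is present, C8–O must not be free while a carbonyl sits at C12 or C13, and C19 must stay at the alcohol level. The C8 ether is an addition to the key-step pair and changes only a protecting group. The gain is a substrate whose only acidic O–H groups are those used or tolerated by the ring closure. The demand is a fluoride source that does not attack the peroxide.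

28 ⇒ 27. The C14–O bond of the dioxane is cut, leaving a hydroperoxide on C17 and a chloride of opposite configuration on C14. This is the only cut that lets both peroxy carbons be set by stereospecific inversions. The gain is that the ring and the C14 centre are traced to one C–Cl centre. The demand is clean direct substitution at a secondary allylic carbon.

27 ⇒ 26 ⇒ 25. The C17–OO bond is cut to an oxirane across C16 and C17, and the oxirane to the E alkene. Two stereocentres are reduced to one alkene geometry and one catalyst. The forward steps must open the oxirane at the tertiary carbon with inversion, and must epoxidise one face of the trisubstituted alkene without touching the C13 methylene. The required (16S,17S)-epoxide calls for the L-series dioxirane catalyst, not the usual D-fructose one.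

25 ⇒ 24 ⇒ 23 ⇒ 22. C14–Cl is traced to C14–OH of opposite configuration, and the carbinol to a ketone. A chromium-mediated union cannot control C14, so the centre is set afterwards by a reagent-controlled reduction. The gain is an explicit handle on C14. The demands are a reduction that distinguishes an α-branched alkenyl group from an allylic methylene, and a chlorination with inversion and no allylic shift.

22 ⇒ 15 + 21. The C13–C14 bond is cut between the alkenyl carbon and the carbonyl carbon. It is the most convergent cut and separates the two stereochemical domains into fragments of eleven and three steps. The demand is a coupling that tolerates an ester, silyl ethers and an enolisable skipped enal.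

21 ⇒ 20 ⇒ 17 + 18, and 17 ⇒ 16. The C15–C16 bond and the C17–methyl bond are cut. The E trisubstituted alkene then comes from an alkyne by syn carbometalation, and C14/C15 from a two-carbon electrophile. The demand is regioselective methyl delivery to the internal alkyne carbon.

15 ⇒ 14 ⇒ 12. The vinyl C13–O bond is traced to a methyl ketone and the C12–C13 bond to an aldehyde at C12. Two carbons are added in one olefination–hydrolysis. The demands are kinetic enolisation towards the methyl group and a C8 oxygen that is already masked.

12 ⇒ 10 ⇒ 9. The two O–Si bonds and the aldehyde are traced to a diol acetal, and the C8–O bond to the exocyclic alkene. Methyl addition to a C8 ketone would enter from the α face and give the wrong carbinol, whereas hydration of the alkene puts oxygen on the α face. The demand is face-selective capture of a tertiary radical.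

9 ⇒ 8 ⇒ 7 ⇒ 6 ⇒ 4. The C7–H bond, the exocyclic C=C bond, the two oxirane C–O bonds and the C6=C7 bond are removed in turn, back to the C8 ketone. C6 is β to that carbonyl, so enone chemistry reaches it and the decalin face bias sets its configuration. The demands are regioselective enolisation towards C7 and α-face epoxidation.

4 ⇒ 3 ⇒ 2 ⇒ 1. The C8 and C12 carbonyls are rejoined through C14 and C13 into the ring-C diene. 1 supplies C4, C5, C9 and C10 in the right absolute configuration together with the ester carbon. The demands are a double ozonolysis of a conjugated diene and the differentiation of aldehyde from ketone.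

## Other disconnections considered

Alternative 1: The cut removes the ring bonds C4–C5 and C9–C10 and the C8–O bond together, leading back to the acyclic epoxy trienone A2. In the forward sense MeAlCl2 would open the C3–C4 oxirane of A2, the two trisubstituted alkenes would add in a chair–chair array, and the side-chain ketone oxygen would end the cascade at C8. The product would be the tricyclic enol ether A1 (rings A and B plus a dihydropyran spanning C8 and C13).
- In its favour: one operation would make two carbocycles and five stereocentres from a single asymmetric epoxidation. The C8 oxygen would arrive α under a β-methyl as a direct consequence of anti addition. On this point the alternative is the better, since the chosen plan relies on face selectivity in a radical hydration (step 8). The enol ether of A1 is also a stored form of the C13 methyl ketone that the chosen plan builds in steps 9 and 10.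
- Against it here: A1 has no oxygen at C6, so an unactivated methylene would have to be oxidised late. It carries a C3 hydroxyl that must be removed, and its C4 CH2O group must be raised to the ester. Cationic cascades ended by a ketone commonly divert part of the material to partly cyclised or eliminated products. Nothing is gained for the peroxide half.
- Comparison: structurally A1 maps onto 14 without the C6 oxygen. Mechanistically it is a cationic polyene cyclisation under epoxide control, against a chiral-pool degradation that inherits C4, C5, C9 and C10. In decalin stereocontrol it is the equal of the chosen plan, and it is independent of a natural resin acid. On step count, the supply of A2 and the corrections at C3, C4 and C6 are expected to outweigh the saving at C8 and C13.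

Alternative 2: The cut is the C6–O bond, with the C4 carboxyl as the directing group. In the forward sense the primary carboxamide A4 would be treated with PhI(OAc)2 and I2 under visible light. The amidyl radical would take the equatorial C6 hydrogen through a six-membered transition state, and iodination at C6, closure by the amide oxygen and hydrolysis would give the γ-lactone A3.
- In its favour: it uses the native carboxyl, and the peri geometry of the chair allows only the α C6–H to be reached (C2–H is remote from an equatorial amide). The C6 configuration is thus fixed by geometry, which is better than the chosen plan, where it rests on the facial bias of an enone epoxidation (step 5). The lactone of A3 also protects the C6 oxygen and the carboxyl at once, and one C–H functionalisation would replace steps 4 to 7.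
- Against it here: the hindered acid must first be converted into the amide and the ketone kept as a dioxolane. The lactone must later be opened to the methyl ester and free C6 hydroxyl against the preference of this peri pair for the closed form. That opening has to be done before the peroxide exists or on the peroxide itself.
- Comparison: both plans start from the same resin-acid degradation, and this alternative is compatible with step 21, which it does not replace. The mechanisms differ (radical C–H abstraction against polar enone chemistry). In step count the two are about equal, because the saving is offset by amide formation, ketal handling and lactone opening with re-esterification.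

Alternative 3: The cut is the C9–C10 bond. In the forward sense a chiral trivalent iodine reagent of the ArI(OAc)2 type would activate the phenol oxygen of the β-keto ester A6. The enol carbon C9 would attack the methyl-bearing para carbon C10, closing ring B and leaving the cross-conjugated dienone A5.
- In its favour: the quaternary C10 and ring B would come enantioselectively from a flat precursor that is a few steps from commodity aromatics. Either enantiomer and analogues would be accessible, and supply would not depend on a resin acid of variable purity. On these points the alternative is the better.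
- Against it here: A5 lacks the C4 quaternary ester (a reductive carboxylation of the C4-methyl enone), the C5 centre, the saturated C1–C3 segment (removal of the C3 ketone and the C1=C2 alkene), the C6 oxygen and the C8 carbinol. Its C11 is an ester carbon that must be extended by two carbons. Enantioselectivity in carbon–carbon dearomatisations with chiral aryl iodanes is usually moderate, and C9 of a β-keto ester is epimerisable.
- Comparison: the mechanism forms the hardest carbocyclic centre directly, but four decalin stereocentres that the chosen plan inherits would each need a step. For the C6 and C8 oxygens the two plans are equal, since both would start from a C8 ketone. The sequence to a compound like 15 is judged clearly longer.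

Key step: step 21

Remark on the chemistry: atoms are numbered as in a labdane (decalin C1–C10, side chain C11–C19; the methylene on C13 and the methyls on C4, C8, C10 and C17 are named by the carbon that bears them), and the L-sorbose-derived enantiomer of the Shi ketone is assumed to be available as a catalyst.

## Route

Step 1
Reactants: 1 levopimaric acid
Product: 2 methyl levopimarate
Conditions: MeI, K2CO3, DMF, rt
Reagents that add atoms: iodomethane, CI
Why: Carboxylate O-alkylation (SN2 on MeI) under mildly basic, acid-free conditions, chosen because acid or heat would isomerise the homoannular diene; no stereocentre is involved.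

Step 2
Reactants: 2 methyl levopimarate
Product: 3 C8-keto C12-aldehyde (ring C cut away; CH2CHO arm on C9)
Conditions: O3, CH2Cl2/MeOH, NaHCO3, −78 °C; then Me2S, −78 °C → rt
Reagents that add atoms: ozone, [O-][O+]=O
Why: Ozonolysis with reductive work-up cleaves both C=C bonds of the ring-C diene, leaving C8 as a ketone and C12 as an aldehyde while C13, C14 and the isopropyl group leave as a keto aldehyde. C9, now α to the ketone, already holds its side chain equatorial, so enolisation should not erode it.

Step 3
Reactants: 3 C8-keto C12-aldehyde
Product: 4 C8-keto C12 dimethyl acetal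
Conditions: HC(OMe)3, MeOH, pyridinium p-toluenesulfonate (cat.), 0 °C → rt
Reagents that add atoms: trimethyl orthoformate, COC(OC)OC; methanol, CO
Why: Chemoselective acid-catalysed acetalisation, much faster at the unhindered aldehyde than at the C8 ketone flanked by the C9 branch; the orthoformate removes water so that the furan-forming pathway of the 1,4-dicarbonyl is not entered.

Step 4
Reactants: 4 C8-keto C12 dimethyl acetal
Product: 6 C6=C7 enone acetal, via trimethylsilyl enol ether 5 (not isolated)
Conditions: LiN(iPr)2, Me3SiCl, THF, −78 °C; then Pd(OAc)2, MeCN, rt
Reagents that add atoms: none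
Why: Kinetic deprotonation by the hindered amide takes the C7 methylene and not the tertiary C9–H, and the trapped enol silane undergoes Saegusa–Ito oxidation to place the alkene at C6–C7. No stereocentre is formed.

Step 5
Reactants: 6 C6=C7 enone acetal
Product: 7 6α,7α-epoxy C8 ketone acetal
Conditions: H2O2 (30% aq.), NaOH, MeOH, 0 °C
Reagents that add atoms: hydrogen peroxide, OO
Why: Weitz–Scheffer nucleophilic epoxidation. Hydroperoxide anion should add to C6 from the α face, because the β face is closed by the axial methyls on C4 and C10, and the enolate closes the oxirane on the same face, fixing the C6–O bond α.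

Step 6
Reactants: 7 6α,7α-epoxy C8 ketone acetal
Product: 8 6α,7α-epoxy C8-methylidene acetal (alkenyl oxirane)
Conditions: Ph3PCH3Br, KOtBu, THF, 0 °C → rt
Reagents that add atoms: methyltriphenylphosphonium bromide, C[P+](c1ccccc1)(c1ccccc1)c1ccccc1.[Br-]
Why: Wittig methylenation; the non-stabilised ylide attacks the ketone and should leave the oxirane, the hindered ester and the acetal alone.

Step 7
Reactants: 8 6α,7α-epoxy C8-methylidene acetal
Product: 9 6α-hydroxy C8-methylidene acetal
Conditions: Pd2(dba)3·CHCl3 (cat.), PBu3, HCO2H, Et3N, 1,4-dioxane, rt
Reagents that add atoms: none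
Why: Tsuji-type hydrogenolysis of an alkenyl oxirane: zerovalent palladium ionises the allylic C7–O bond, formate decarboxylates to a palladium hydride, and hydride goes to C7, so the α C6–O bond is untouched and the exocyclic alkene is kept. Hydride delivery to the methylene terminus would give the C7=C8 isomer, which leads to the same tertiary radical in step 8.

Step 8
Reactants: 9 6α-hydroxy C8-methylidene acetal
Product: 10 6α,8α-diol acetal (8β-methyl)
Conditions: Co(acac)2 (cat.), PhSiH3, O2 (1 atm), THF, rt
Reagents that add atoms: dioxygen, O=O
Why: Mukaiyama hydration (metal-hydride hydrogen-atom transfer, then capture by O2). The hydrogen atom goes to the terminal carbon and the tertiary C8 radical should be trapped on the α face, since the axial β approach is blocked by the 1,3-related axial methyl on C10, giving the 8α-hydroxy-8β-methyl carbinol.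

Step 9
Reactants: 10 6α,8α-diol acetal
Product: 12 6α,8α-bis(triethylsilyloxy) C12 aldehyde, via bis(triethylsilyl) ether acetal 11 (not isolated)
Conditions: Et3SiOTf (5 equiv), 2,6-lutidine, CH2Cl2, −40 → 0 °C; then H2O, rt
Reagents that add atoms: triethylsilyl trifluoromethanesulfonate, CC[Si](CC)(CC)OS(=O)(=O)C(F)(F)F; water, O
Why: Silyl triflate with a hindered pyridine silylates the secondary and the tertiary hydroxyl, and the same pair ionises the aldehyde dimethyl acetal to a pyridinium adduct that water converts into the aldehyde, a known non-acidic acetal cleavage that spares silyl ethers. Masking C8–O before the aldehyde appears prevents lactol formation.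

Step 10
Reactants: 12 6α,8α-bis(triethylsilyloxy) C12 aldehyde
Product: 14 C13 methyl ketone, via methyl enol ether 13 (not isolated)
Conditions: (1-methoxyethyl)triphenylphosphonium chloride, KN(SiMe3)2, THF, −78 → 0 °C; then 1 M aq. oxalic acid, THF, 0 °C → rt
Reagents that add atoms: (1-methoxyethyl)triphenylphosphonium chloride, COC(C)[P+](c1ccccc1)(c1ccccc1)c1ccccc1.[Cl-]; water, O
Why: Wittig alkoxy-olefination with the α-methoxyethylidene ylide forms the C12–C13 bond as a methyl enol ether, and mild acid hydrolysis delivers the methyl ketone. The enol ether should hydrolyse far faster than the triethylsilyl ethers.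

Step 11
Reactants: 14 C13 methyl ketone
Product: 15 decalin enol triflate (CH2=C(OTf)–C12H2–C11H2–C9)
Conditions: KN(SiMe3)2, THF, −78 °C; then PhNTf2, −78 → 0 °C
Reagents that add atoms: N-phenylbis(trifluoromethanesulfonimide), O=S(=O)(N(c1ccccc1)S(=O)(=O)C(F)(F)F)C(F)(F)F
Why: Kinetic enolisation of a methyl ketone by a bulky amide occurs at the methyl group, and O-sulfonylation gives the 1-alken-2-yl triflate.

Step 12
Reactants: 16 3-butyn-1-ol
Product: 17 4-(tert-butyldimethylsilyloxy)but-1-yne
Conditions: t-BuMe2SiCl, imidazole, CH2Cl2, 0 °C → rt
Reagents that add atoms: tert-butyldimethylsilyl chloride, CC(C)(C)[Si](C)(C)Cl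
Why: Standard silylation of a primary alcohol.

Step 13
Reactants: 17 4-(tert-butyldimethylsilyloxy)but-1-yne; 18 ethylene oxide
Product: 20 (E)-6-(tert-butyldimethylsilyloxy)-4-methylhex-3-en-1-ol, via alkenylalane 19 (not isolated)
Conditions: AlMe3, Cp2ZrCl2 (0.25 equiv), CH2Cl2, 0 °C → rt; then n-BuLi, THF, −78 °C; 18, −78 °C → rt
Reagents that add atoms: trimethylaluminium, C[Al](C)C
Why: Negishi zirconium-catalysed carboalumination adds methyl and aluminium syn across the alkyne with methyl on the internal carbon, which defines the E trisubstituted alkene. The derived alanate opens the oxirane with retention of alkene geometry and forms the C15–C16 bond.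

Step 14
Reactants: 20 (E)-6-(tert-butyldimethylsilyloxy)-4-methylhex-3-en-1-ol
Product: 21 (E)-6-(tert-butyldimethylsilyloxy)-4-methylhex-3-enal
Conditions: Dess–Martin periodinane, NaHCO3, CH2Cl2, 0 °C; used at once
Reagents that add atoms: none
Why: Dess–Martin oxidation under bicarbonate buffering is neutral enough to keep the β,γ-alkene out of conjugation.

Step 15
Reactants: 15 decalin enol triflate; 21 (E)-6-(tert-butyldimethylsilyloxy)-4-methylhex-3-enal
Product: 22 C14 allylic alcohol as a mixture of C14 epimers
Conditions: CrCl2 (4 equiv), NiCl2 (2 mol %), degassed DMF, rt
Reagents that add atoms: none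
Why: Nozaki–Hiyama–Kishi coupling: nickel inserts into the C–OTf bond, the alkenyl group passes to chromium and adds to the aldehyde only, tolerating the ester, the silyl ethers and the enolisable skipped enal. C14 forms without control and is corrected in steps 16 and 17.

Step 16
Reactants: 22 C14 allylic alcohol (epimer mixture)
Product: 23 C14 enone (α-methylene ketone)
Conditions: Dess–Martin periodinane, NaHCO3, CH2Cl2, 0 °C → rt
Reagents that add atoms: none
Why: Dess–Martin oxidation converges both C14 epimers on one enone under buffered conditions that should not move the β,γ-alkene.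

Step 17
Reactants: 23 C14 enone
Product: 24 (14R)-allylic alcohol
Conditions: (S)-Me-CBS oxazaborolidine [(S)-1-methyl-3,3-diphenyltetrahydro-1H,3H-pyrrolo[1,2-c][1,3,2]oxazaborole] (0.5 equiv), catecholborane, toluene, −78 °C
Reagents that add atoms: none
Why: Corey–Bakshi–Shibata reduction: the ketone binds the oxazaborolidine boron anti to its larger, α-branched alkenyl substituent and hydride is delivered within the complex, which for the (S)-catalyst should give the (14R)-carbinol in the same sense as aryl alkyl ketones. Catecholborane at −78 °C does not hydroborate the alkenes.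

Step 18
Reactants: 24 (14R)-allylic alcohol
Product: 25 (14S)-allylic chloride
Conditions: PPh3, Cl3CC(O)CCl3, CH2Cl2, −20 → 0 °C
Reagents that add atoms: hexachloroacetone, ClC(Cl)(Cl)C(=O)C(Cl)(Cl)Cl
Why: Appel-type chlorination: the alkoxyphosphonium ion is displaced by chloride with inversion to the (14S)-chloride. With hexachloroacetone the counter-ion is the pentachloroacetone enolate, so free chloride stays low and allylic transposition and epimerisation are suppressed.

Step 19
Reactants: 25 (14S)-allylic chloride
Product: 26 (14S)-chloro (16S,17S)-epoxide
Conditions: ent-Shi ketone [1,2:4,5-di-O-isopropylidene-β-L-erythro-2,3-hexodiulo-2,6-pyranose] (0.3 equiv), KHSO5 (as 2KHSO5·KHSO4·K2SO4), K2CO3, Bu4NHSO4, MeCN/CH2(OMe)2/aq. Na2B4O7 buffer (pH 10.5), 0 °C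
Reagents that add atoms: potassium peroxymonosulfate, [K+].[O-]S(=O)(=O)OO
Why: Shi epoxidation by the chiral dioxirane through a spiro transition state; the L-series ketone is needed because the D-fructose catalyst gives (R,R)-epoxides from E trisubstituted alkenes of this type. The electron-rich trisubstituted alkene should react in preference to the 1,1-disubstituted alkene, which is deactivated by the allylic chlorine.

Step 20
Reactants: 26 (14S)-chloro (16S,17S)-epoxide
Product: 27 (14S)-chloro (16S)-hydroxy (17R)-hydroperoxide
Conditions: H2O2 (anhydrous solution in Et2O, excess), H3PMo12O40 (cat.), Et2O, 0 °C → rt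
Reagents that add atoms: hydrogen peroxide, OO
Why: Acid-catalysed perhydrolysis (epoxide ring opening by H2O2): the activated oxirane is attacked at the tertiary C17, which carries more positive charge, from the side opposite the C–O bond. This inverts C17 while C16 keeps its oxygen and configuration.

Step 21
Reactants: 27 (14S)-chloro (16S)-hydroxy (17R)-hydroperoxide
Product: 28 (14R,16S,17R)-1,2-dioxane with free C16 hydroxyl and silylated C6, C8 and C19 oxygens
Conditions: Cs2CO3 (1.5 equiv), DMF, 0 °C → rt
Reagents that add atoms: none
Why: Cs2CO3 ionises only the hydroperoxide, the most acidic O–H present, and the outer oxygen of the C17 peroxy anion attacks C14 from the face opposite chloride in an intramolecular SN2 displacement that forms the C14–O bond. The closest known reaction type is the base-mediated intramolecular alkylation of hydroperoxides by halides or sulfonates, which gives 1,2-dioxanes and 1,2-dioxolanes. The ring closes in a 6-exo-tet mode, the breaking C–Cl bond lying outside the new ring made of C14, C15, C16, C17 and the two oxygens. The only new stereocentre, C14, is controlled by the configuration of the (14S)-chloride: backside attack gives the (14R)-peroxide, and C16 and C17 are not touched. Since C17 was inverted in step 20 and C14 is inverted here, the relative configuration across the peroxide is fixed by two stereospecific events, and the resulting chair carries the C13 substituent axially, which an equilibrating closure would not favour. The step needs direct substitution at C14 over attack at the alkene terminus, elimination and ionisation: attack at the methylene would require an eight-membered transition state, the α-effect nucleophile is only weakly basic, and carbonate in DMF at low temperature without added halide disfavours elimination, ion-pair scrambling and chloride exchange. The C16 hydroxyl stays protonated under carbonate, which holds back oxetane formation and cleavage of the 1,2-hydroxy hydroperoxide, and a short reaction time limits Kornblum–DeLaMare opening of the product at the allylic C14–H.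

Step 22
Reactants: 28 (14R,16S,17R)-1,2-dioxane, silylated
Product: 29 dioxane tetraol (free C6, C8, C16 and C19 hydroxyls)
Conditions: HF·pyridine, pyridine, THF, 0 °C → rt
Reagents that add atoms: none
Why: Fluoride-mediated desilylation under buffered, non-reducing conditions to which dialkyl peroxides are inert; the tertiary C8 ether is the slowest and sets the reaction time.

Step 23
Reactants: 29 dioxane tetraol
Product: 31 CNP0162504.1, via lactol 30 (not isolated)
Conditions: TEMPO (0.2 equiv), PhI(OAc)2 (2.5 equiv), CH2Cl2, rt
Reagents that add atoms: none
Why: Aminoxyl-catalysed oxidation takes the primary C19 alcohol to the aldehyde, which the C16 hydroxyl captures as a five-membered lactol that is oxidised again to the γ-lactone. The hindered secondary C6 hydroxyl and the tertiary C8 hydroxyl should not be oxidised at a useful rate, and the O–O bond is inert to the oxoammonium salt.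

## Compound list

1 | levopimaric acid (abieta-8(14),12-dien-18-oic acid) | CC(C)C1=CC[C@@H]2[C@@]3(C)CCC[C@@](C)(C(=O)O)[C@@H]3CCC2=C1 | starting material
2 | methyl levopimarate | CC(C)C1=CC[C@@H]2[C@@]3(C)CCC[C@@](C)(C(=O)OC)[C@@H]3CCC2=C1 | intermediate
3 | C8-keto C12-aldehyde (trans-decalin of 2 with C8=O and CH2CHO on C9) | O=CC[C@@H]1[C@@]2(C)CCC[C@@](C)(C(=O)OC)[C@@H]2CCC1=O | intermediate
4 | C8-keto C12 dimethyl acetal | COC(OC)C[C@@H]1[C@@]2(C)CCC[C@@](C)(C(=O)OC)[C@@H]2CCC1=O | intermediate
5 | C7=C8 trimethylsilyl enol ether of 4 (not isolated) | COC(OC)C[C@@H]1[C@@]2(C)CCC[C@@](C)(C(=O)OC)[C@@H]2CC=C1O[Si](C)(C)C | intermediate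
6 | C6=C7 enone acetal | COC(OC)C[C@@H]1[C@@]2(C)CCC[C@@](C)(C(=O)OC)[C@@H]2C=CC1=O | intermediate
7 | 6α,7α-epoxy C8 ketone acetal | COC(OC)C[C@@H]1[C@@]2(C)CCC[C@@](C)(C(=O)OC)[C@@H]2[C@H]3O[C@H]3C1=O | intermediate
8 | 6α,7α-epoxy C8-methylidene acetal | COC(OC)C[C@@H]1[C@@]2(C)CCC[C@@](C)(C(=O)OC)[C@@H]2[C@H]3O[C@H]3C1=C | intermediate
9 | 6α-hydroxy C8-methylidene acetal | COC(OC)C[C@@H]1[C@@]2(C)CCC[C@@](C)(C(=O)OC)[C@@H]2[C@@H](O)CC1=C | intermediate
10 | 6α,8α-diol acetal (8β-methyl) | COC(OC)C[C@@H]1[C@@]2(C)CCC[C@@](C)(C(=O)OC)[C@@H]2[C@@H](O)C[C@@]1(C)O | intermediate
11 | 6α,8α-bis(triethylsilyloxy) dimethyl acetal (not isolated) | COC(OC)C[C@@H]1[C@@]2(C)CCC[C@@](C)(C(=O)OC)[C@@H]2[C@@H](O[Si](CC)(CC)CC)C[C@@]1(C)O[Si](CC)(CC)CC | intermediate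
12 | 6α,8α-bis(triethylsilyloxy) C12 aldehyde | O=CC[C@@H]1[C@@]2(C)CCC[C@@](C)(C(=O)OC)[C@@H]2[C@@H](O[Si](CC)(CC)CC)C[C@@]1(C)O[Si](CC)(CC)CC | intermediate
13 | C12=C13 methyl enol ether, either geometry (not isolated) | COC(C)=CC[C@@H]1[C@@]2(C)CCC[C@@](C)(C(=O)OC)[C@@H]2[C@@H](O[Si](CC)(CC)CC)C[C@@]1(C)O[Si](CC)(CC)CC | intermediate
14 | C13 methyl ketone | CC(=O)CC[C@@H]1[C@@]2(C)CCC[C@@](C)(C(=O)OC)[C@@H]2[C@@H](O[Si](CC)(CC)CC)C[C@@]1(C)O[Si](CC)(CC)CC | intermediate
15 | decalin enol triflate | C=C(OS(=O)(=O)C(F)(F)F)CC[C@@H]1[C@@]2(C)CCC[C@@](C)(C(=O)OC)[C@@H]2[C@@H](O[Si](CC)(CC)CC)C[C@@]1(C)O[Si](CC)(CC)CC | intermediate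
16 | 3-butyn-1-ol | C#CCCO | starting material
17 | 4-(tert-butyldimethylsilyloxy)but-1-yne | C#CCCO[Si](C)(C)C(C)(C)C | intermediate
18 | ethylene oxide | C1CO1 | starting material
19 | (E)-[4-(tert-butyldimethylsilyloxy)-2-methylbut-1-enyl]dimethylalane (not isolated) | C[Al](C)/C=C(\C)CCO[Si](C)(C)C(C)(C)C | intermediate
20 | (E)-6-(tert-butyldimethylsilyloxy)-4-methylhex-3-en-1-ol | OCC/C=C(\C)CCO[Si](C)(C)C(C)(C)C | intermediate
21 | (E)-6-(tert-butyldimethylsilyloxy)-4-methylhex-3-enal | O=CC/C=C(\C)CCO[Si](C)(C)C(C)(C)C | intermediate
22 | C14 allylic alcohol, mixture of C14 epimers | C=C(CC[C@@H]1[C@@]2(C)CCC[C@@](C)(C(=O)OC)[C@@H]2[C@@H](O[Si](CC)(CC)CC)C[C@@]1(C)O[Si](CC)(CC)CC)C(O)C/C=C(\C)CCO[Si](C)(C)C(C)(C)C | intermediate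
23 | C14 enone | C=C(CC[C@@H]1[C@@]2(C)CCC[C@@](C)(C(=O)OC)[C@@H]2[C@@H](O[Si](CC)(CC)CC)C[C@@]1(C)O[Si](CC)(CC)CC)C(=O)C/C=C(\C)CCO[Si](C)(C)C(C)(C)C | intermediate
24 | (14R)-allylic alcohol | C=C(CC[C@@H]1[C@@]2(C)CCC[C@@](C)(C(=O)OC)[C@@H]2[C@@H](O[Si](CC)(CC)CC)C[C@@]1(C)O[Si](CC)(CC)CC)[C@H](O)C/C=C(\C)CCO[Si](C)(C)C(C)(C)C | intermediate
25 | (14S)-allylic chloride | C=C(CC[C@@H]1[C@@]2(C)CCC[C@@](C)(C(=O)OC)[C@@H]2[C@@H](O[Si](CC)(CC)CC)C[C@@]1(C)O[Si](CC)(CC)CC)[C@@H](Cl)C/C=C(\C)CCO[Si](C)(C)C(C)(C)C | intermediate
26 | (14S)-chloro (16S,17S)-epoxide | C=C(CC[C@@H]1[C@@]2(C)CCC[C@@](C)(C(=O)OC)[C@@H]2[C@@H](O[Si](CC)(CC)CC)C[C@@]1(C)O[Si](CC)(CC)CC)[C@@H](Cl)C[C@@H]1O[C@@]1(C)CCO[Si](C)(C)C(C)(C)C | intermediate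
27 | (14S)-chloro (16S)-hydroxy (17R)-hydroperoxide (key-step precursor) | C=C(CC[C@@H]1[C@@]2(C)CCC[C@@](C)(C(=O)OC)[C@@H]2[C@@H](O[Si](CC)(CC)CC)C[C@@]1(C)O[Si](CC)(CC)CC)[C@@H](Cl)C[C@H](O)[C@](CCO[Si](C)(C)C(C)(C)C)(C)OO | intermediate
28 | (14R,16S,17R)-1,2-dioxane with C16 hydroxyl, silylated at C6, C8 and C19 (key-step product) | C=C(CC[C@@H]1[C@@]2(C)CCC[C@@](C)(C(=O)OC)[C@@H]2[C@@H](O[Si](CC)(CC)CC)C[C@@]1(C)O[Si](CC)(CC)CC)[C@H]1C[C@H](O)[C@](CCO[Si](C)(C)C(C)(C)C)(C)OO1 | intermediate
29 | dioxane tetraol | C=C(CC[C@@H]1[C@@]2(C)CCC[C@@](C)(C(=O)OC)[C@@H]2[C@@H](O)C[C@@]1(C)O)[C@H]1C[C@H](O)[C@](CCO)(C)OO1 | intermediate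
30 | C19 lactol, either anomer (not isolated) | C=C(CC[C@@H]1[C@@]2(C)CCC[C@@](C)(C(=O)OC)[C@@H]2[C@@H](O)C[C@@]1(C)O)[C@H]1C[C@@H]2OC(O)C[C@@]2(C)OO1 | intermediate
31 | CNP0162504.1 | C=C(CC[C@@H]1[C@@]2(C)CCC[C@@](C)(C(=O)OC)[C@@H]2[C@@H](O)C[C@@]1(C)O)[C@H]1C[C@@H]2OC(=O)C[C@@]2(C)OO1 | target

## Step count and least certain steps

Total: 23 steps. Longest linear sequence: 20 steps (steps 1–11 and 15–23, from 1); the side-chain fragment takes steps 12–14.

Step 21 (key step).
- What may go wrong: loss of HCl towards a diene, cleavage of the 1,2-hydroxy hydroperoxide, or Kornblum–DeLaMare opening of the product at the allylic C14–H may outrun the substitution. The peroxy anion is also a base and C14 is secondary.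
- Fallback: the order in which the two C–O bonds are made is reversed. Setting out from 26, the chloride is displaced intermolecularly, with inversion, by the caesium salt of 2-methoxyprop-2-yl hydroperoxide (CsOH·H2O, DMF, 0 °C) to give the (14R)-peroxyketal epoxide F1. Aqueous acetic acid then releases the (14R)-hydroperoxy epoxide F2. A catalytic amount of camphorsulfonic acid in CH2Cl2 lets its outer oxygen open the oxirane at the tertiary C17 with inversion, the six-membered ring being favoured over the five-membered one by the tertiary centre. This returns to the route at 28. The stereochemical logic of two inversions is unchanged, and no 1,2-hydroxy hydroperoxide meets base.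

Step 20.
- What may go wrong: the acid catalyst may strip the silyl ethers, the secondary C6 ether first, because heteropoly acids cleave silyl ethers. The liberated C6 hydroxyl would then sit beside the ester during the basic closure.
- Fallback: the end game is run without protecting groups. Setting out from 26, the three silyl ethers are removed first with Et3N·3HF (THF, rt), which should leave a trisubstituted oxirane and an allylic chloride intact, to give the desilylated epoxy chloride F3. Perhydrolysis under the conditions of step 20 then has no acid-labile group to lose and gives the hydroxy hydroperoxide F4. Its closure with Cs2CO3 as in step 21 returns to the route at 29, so step 22 falls away. The price is a free C6 hydroxyl next to the ester during the closure.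

Step 18.
- What may go wrong: allylic transposition (chloride entering at the methylene terminus) or erosion of configuration at C14 through ion-pair collapse, because the oxyphosphonium group sits on a secondary allylic carbon.
- Fallback: activation is separated from substitution. Setting out from 24, (MeSO2)2O and Et3N at −40 °C give the (14R)-methanesulfonate F5 with retention. It is not purified and is treated cold with one equivalent of LiCl in THF/DMF at −20 °C, an SN2 displacement with inversion that returns to the route at 25. One equivalent of chloride and the low temperature guard against degenerate exchange.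

Step 17.
- What may go wrong: modest facial discrimination, because the two ketone substituents differ little in bulk, or drift of the β,γ-alkene of 23 into conjugation before reduction.
- Fallback: the fragments are united under catalyst control. Setting out from 15 and 21, a catalytic asymmetric Nozaki–Hiyama–Kishi coupling would form the C13–C14 bond and the (14R)-carbinol together. The conditions would be CrCl2 with a chiral sulfonamide–oxazoline ligand, a NiCl2·2,9-dimethyl-1,10-phenanthroline co-catalyst, Mn, Cp2ZrCl2, LiCl and MeCN. This returns to the route at 24 and removes 22 and 23. The ligand enantiomer would be chosen on a small scale. No new compound arises.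

Step 8.
- What may go wrong: insufficient facial selectivity in the capture of the planar C8 radical, which would give the 8-epimer, because the preference rests only on the axial C10 methyl.
- Fallback: a polar, face-selective epoxidation followed by a two-step reduction. Setting out from 9, m-chloroperbenzoic acid (NaHCO3, CH2Cl2, 0 °C) should attack the exocyclic alkene from the α face, helped by the C6 hydroxyl, to give the 8α,17-epoxide F6. LiI/AcOH in THF opens it at the primary carbon to the iodohydrin F7, and Bu3SnH/AIBN (toluene, 80 °C) removes iodine to return to the route at 10. The ester rules out a hydride opening of the epoxide, hence the iodide detour.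

## Further compounds

F1 | step 21 | (14R)-peroxyketal epoxide (2-methoxyprop-2-ylperoxy group on C14, 16S,17S-epoxide) | C=C(CC[C@@H]1[C@@]2(C)CCC[C@@](C)(C(=O)OC)[C@@H]2[C@@H](O[Si](CC)(CC)CC)C[C@@]1(C)O[Si](CC)(CC)CC)[C@H](OOC(C)(C)OC)C[C@@H]1O[C@@]1(C)CCO[Si](C)(C)C(C)(C)C
F2 | step 21 | (14R)-hydroperoxy epoxide | C=C(CC[C@@H]1[C@@]2(C)CCC[C@@](C)(C(=O)OC)[C@@H]2[C@@H](O[Si](CC)(CC)CC)C[C@@]1(C)O[Si](CC)(CC)CC)[C@H](OO)C[C@@H]1O[C@@]1(C)CCO[Si](C)(C)C(C)(C)C
F3 | step 20 | desilylated epoxy chloride (free C6, C8 and C19 hydroxyls) | C=C(CC[C@@H]1[C@@]2(C)CCC[C@@](C)(C(=O)OC)[C@@H]2[C@@H](O)C[C@@]1(C)O)[C@@H](Cl)C[C@@H]1O[C@@]1(C)CCO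
F4 | step 20 | desilylated hydroxy hydroperoxide (14S-chloride, 16S-hydroxyl, 17R-hydroperoxide) | C=C(CC[C@@H]1[C@@]2(C)CCC[C@@](C)(C(=O)OC)[C@@H]2[C@@H](O)C[C@@]1(C)O)[C@@H](Cl)C[C@H](O)[C@](CCO)(C)OO
F5 | step 18 | (14R)-methanesulfonate | C=C(CC[C@@H]1[C@@]2(C)CCC[C@@](C)(C(=O)OC)[C@@H]2[C@@H](O[Si](CC)(CC)CC)C[C@@]1(C)O[Si](CC)(CC)CC)[C@H](OS(C)(=O)=O)C/C=C(\C)CCO[Si](C)(C)C(C)(C)C
F0 | step 17 | none | none
F6 | step 8 | 8α,17-epoxide (spiro-oxirane at C8, 6α-hydroxyl) | COC(OC)C[C@@H]1[C@@]2(C)CCC[C@@](C)(C(=O)OC)[C@@H]2[C@@H](O)C[C@]13CO3
F7 | step 8 | iodohydrin (8α-hydroxyl, 8β-iodomethyl) | COC(OC)C[C@@H]1[C@@]2(C)CCC[C@@](C)(C(=O)OC)[C@@H]2[C@@H](O)C[C@@]1(CI)O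
A1 | alternative 1 | tricyclic enol ether (rings A and B with a dihydropyran across C8 and C13) | CC1=CC[C@@H]2[C@@]3(C)CC[C@H](O)[C@@](C)(CO[Si](c4ccccc4)(c4ccccc4)C(C)(C)C)[C@@H]3CC[C@@]2(C)O1
A2 | alternative 1 | acyclic (E,E)-epoxy trienone with silylated hydroxymethyl on the oxirane | CC(=O)CC/C=C(\C)CC/C=C(\C)CC[C@@H]1O[C@@]1(C)CO[Si](c1ccccc1)(c1ccccc1)C(C)(C)C
A3 | alternative 2 | γ-lactone from the C4 carboxyl to C6 (C8 dioxolane, C12 silyl ether) | CC(C)(C)[Si](C)(C)OCC[C@@H]1[C@@]2(C)CCC[C@@](C)(C(=O)O5)[C@@H]2[C@@H]5CC13OCCO3
A4 | alternative 2 | C4 primary carboxamide (C8 dioxolane, C12 silyl ether) | CC(C)(C)[Si](C)(C)OCC[C@@H]1[C@@]2(C)CCC[C@@](C)(C(N)=O)[C@@H]2CCC13OCCO3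
A5 | alternative 3 | bicyclic dienone β-keto ester | COC(=O)[C@@H]1[C@@]2(C)C=CC(=O)C(C)=C2CCC1=O
A6 | alternative 3 | methyl 5-(3-hydroxy-2,6-dimethylphenyl)-3-oxopentanoate | COC(=O)CC(=O)CCc1c(C)ccc(O)c1C
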